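**The vessel.** The vessel was closed and stirred, and electrophile plus product stayed at the charge, 99.9% at the last beta reading. Yet the electrophile slowed early.

| flask | electrophile | nucleophile | remark | time |
|---|---|---|---|---|
| beta | 0.60 M | 1.5 equiv | run made earlier |  |
| epsilon | 0.20 M | 1.5 equiv | run made earlier |  |
| Friday's | 0.40 M | 1.50 equiv |  | 30 min |
| Tuesday's | 0.40 M | 2.20 equiv |  | 30 min |
| Saturday's | 0.40 M | 3.40 equiv |  | 30 min |

- beta (time / min: electrophile / %, product / %): 0.833: 86.2, 14.0; 1.50: 78.5, 20.9; 3.00: 67.9, 32.1; 6.00: 57.9, 42.5; 10.0: 51.0, 48.9
- epsilon (time / min: electrophile / %, product / %): 0.833: 94.6, 5.0; 1.50: 91.1, 7.9; 3.00: 86.2, 14.1; 6.00: 77.7, 22.2; 10.0: 72.6, 28.7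

(scatter of a reading: 0.3 percentage points)



* part of the electrophile that has reacted at the end, Friday's
* part of the electrophile that has reacted at the end, Tuesday's
* part of the electrophile that has reacted at the end, Saturday's
* what raising the equivalents of nucleophile from its lowest to its highest value here does to the part of the electrophile that has reacted (changes below 5 percentage points count as none) (it rises / it falls / no change)

**Turned round.** A flat trend needed Saturday's to end within 5 percentage points of Friday's. So I followed one nucleophile molecule and asked two things: what chance it had of being free to attack, and how many such molecules each electrophile cost.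

**The fork.** The first epsilon reading gave me a rate constant 0.222 L mol⁻¹ min⁻¹, taking all nucleophile as free then. The slope between the last two readings of each run then gave the free share of the nucleophile left. At a cost of one, the share read 0.228 in beta and 0.305 in epsilon. At a cost of two, it read 0.404 and 0.381, a closer pair. I kept the cost of two and the mean, the free share φ = 0.392, the chance that a surviving nucleophile molecule can attack.

**My reckoning.** With b half the equivalents, c the electrophile charge, R = 2·k·c·φ·t, here 2.09, and E = exp(R(b−1)), the fraction reacted is b(E−1)/(bE−1). That gave me 55.0% for Friday's, 71.9% for Tuesday's and 89.0% for Saturday's. The span of 34 points stood far from flat. On this cost, nucleophile was the limiting reagent of Friday's.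

**The forecast.** The forecast said 54%, 62% and 70%, and it rises, on this ground: “Conversion therefore stalls at a plateau that rises with nucleophile charge”. My Tuesday's and Saturday's figures stood higher.

**The flask.** Friday's reached 55.8%, Tuesday's 73.9% and Saturday's 91.6%: it rises, by 36 points.

    nucleophile ⇌ dormant form (K = 1.60, k = 0.00200 s⁻¹)
    nucleophile + acid set free ⇌ protonated nucleophile, settled at all times (K = 1500 L mol⁻¹)
    electrophile + nucleophile → acid set free + product (k = 0.00380 L mol⁻¹ s⁻¹)

At 30.0 min in Friday's, protonated nucleophile equalled 55.0% of the electrophile charged, beside product at 55.8%. With φ held at 0.392, my Saturday's figure lay 2.6 points below the flask. For the neighbour of Saturday's charged with 0.850 equiv of nucleophile, the same φ gives 34.1%, and that neighbour reached 34.1%.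

Readings and results are calculated with made-up constants, noise included.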